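**Retrosynthetic overview**

1. Enone Cα=Cβ bond: Claisen–Schmidt condensation of the 5-acetyl-6-hydroxy-2,3-dihydrobenzofuran with 2,2-dimethylchroman-6-carbaldehyde (chroman ring from phenol and isoprene, then Rieche formylation).
2. Aryl–acetyl bond at C5: bromination, bromine–lithium exchange, Weinreb amide; the O6 benzyl ether is hydrogenolysed before the enone exists.
3. Feature on which the strategy rests: the dihydrofuran ring (O1, C2, C3, C3a, C7a) with the C2 stereocentre carrying C(CH3)2OH is a constitutional isomer of the pyran ring of a 2,2-dimethylchroman-3-ol. Its O1–C2 bond is made by a 1,2-shift of the ring oxygen from the gem-dimethyl carbon to the carbinol carbon of a chroman-3-yl mesylate through an oxiranium ion (pyran-to-dihydrofuran contraction with inversion at that carbon).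
4. Chromanol stereocentre: Jacobsen epoxidation of the flat C3=C4 bond of 7-(benzyloxy)-2,2-dimethyl-2H-chromene, then hydride opening at benzylic C4.
5. Ring order: pyran (chromenylation of 3-(benzyloxy)phenol with 3-methylbut-2-enal), oxirane, contraction of the pyran to the dihydrofuran; the chroman of the aldehyde is made separately.

Key step: step 5

Assumption: the (S,S)-salen manganese chloride catalyst is taken to deliver the (3S,4S)-epoxide, as with other 2,2-dimethyl-2H-chromenes; the configuration of the chromanol is to be confirmed before mesylation, and the (R,R)-catalyst would be used if the opposite sense were found.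

**Route**

Step 1
Reactants: 1 3-(benzyloxy)phenol; 2 3-methylbut-2-enal
Product: 5 7-(benzyloxy)-2,2-dimethyl-2H-chromene, via benzodioxaborin 3 (not isolated), via o-quinone methide 4 (not isolated)
Conditions: PhB(OH)2 (1 equiv), AcOH (cat.), toluene, reflux, azeotropic removal of water
Reagents that add atoms: none
Why: Phenylboronic acid-templated ortho-condensation (chromenylation): the aryl boronate delivers the aldehyde to the ortho carbon para to the benzyloxy group to give 3, which fragments thermally to 4 and closes by oxa-6π-electrocyclisation, the hindered position between the two oxygens being avoided.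

Step 2
Reactants: 5 7-(benzyloxy)-2,2-dimethyl-2H-chromene
Product: 6 (3S,4S)-7-(benzyloxy)-3,4-epoxy-2,2-dimethylchroman
Conditions: (S,S)-N,N'-bis(3,5-di-tert-butylsalicylidene)-1,2-cyclohexanediaminomanganese chloride (4 mol%), 4-phenylpyridine N-oxide, NaOCl aq (pH 11.3), CH2Cl2, 0 °C; crude product used at once
Reagents that add atoms: sodium hypochlorite, [Na+].[O-]Cl
Why: Jacobsen epoxidation, for which conjugated cis-disubstituted 2,2-dimethylchromenes are among the best substrates; the catalyst transfers oxygen to one face of the C3=C4 bond and so sets C3 and C4 together, and the basic medium protects the acid-labile electron-rich benzylic epoxide.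

Step 3
Reactants: 6 (3S,4S)-7-(benzyloxy)-3,4-epoxy-2,2-dimethylchroman
Product: 7 (S)-7-(benzyloxy)-2,2-dimethylchroman-3-ol
Conditions: LiAlH4, THF, 0 °C; then H2O, NaOH aq
Reagents that add atoms: none
Why: Hydride opening of the epoxide (LiAlH4 reduction) should occur at the activated benzylic C4 and not at C3, which is shielded by the adjacent quaternary carbon; the C3–O bond is not broken, so C3 keeps its (S) configuration.

Step 4
Reactants: 7 (S)-7-(benzyloxy)-2,2-dimethylchroman-3-ol
Product: 8 (S)-7-(benzyloxy)-2,2-dimethylchroman-3-yl methanesulfonate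
Conditions: MsCl, Et3N, CH2Cl2, 0 °C
Reagents that add atoms: methanesulfonyl chloride, CS(=O)(=O)Cl
Why: O-Sulfonylation (mesylation through the sulfene) takes place at oxygen only, so the C3 configuration is retained.

Step 5
Reactants: 8 (S)-7-(benzyloxy)-2,2-dimethylchroman-3-yl methanesulfonate
Product: 10 (R)-2-[6-(benzyloxy)-2,3-dihydrobenzofuran-2-yl]propan-2-ol, via oxiranium ion 9 (not isolated)
Conditions: 2,6-lutidine (1.5 equiv), (CF3)2CHOH–H2O 3:1, 60 °C
Reagents that add atoms: water, O
Why: In this strongly ionising, weakly nucleophilic aqueous medium the C3–OMs bond should ionise with anchimeric assistance from ring oxygen O1, whose C2–O1 bond is antiperiplanar to the leaving group in the half-chair with an equatorial mesylate; O1 bonds to C3 to give bridged oxiranium ion 9, which water opens at the tertiary C2 carbon, where most of the positive charge resides, so that the O1–C2 bond of the pyran is exchanged for O1–C3 and C2 becomes the carbinol carbon. The closest known reaction type is ring contraction of cyclic ethers carrying a beta leaving group by ring-oxygen participation (pyranoside to 2,5-anhydro sugar contraction) and the related contraction of activated 2,2-dimethylchroman-3-ols to 2-substituted 2,3-dihydrobenzofurans. The five-membered ring is therefore closed by a 1,2-shift of the aryloxy oxygen and not by a direct cyclisation, the only nucleophilic closure being the 3-exo-tet formation of the oxiranium ring, which is opened again in the same step. No stereocentre is made from a flat carbon: the C3 configuration of 8 controls the result, backside entry of O1 inverting C3 so that the (S)-mesylate should give the (R)-configured C2 of the dihydrofuran without passing through a free secondary cation. The step needs O1 participation to outrun E2 loss of an H4 proton, a 1,2-hydride shift from C4 and aryl participation; the hindered weak base, the neopentyl-like C3 that resists direct substitution, the tertiary site for the charge in 9 and the ring fusion, which keeps C4a out of a phenonium geometry, should secure this. Capture by water must also outrun loss of a methyl proton, which the large excess of water favours.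

Step 6
Reactants: 10 (R)-2-[6-(benzyloxy)-2,3-dihydrobenzofuran-2-yl]propan-2-ol
Product: 11 (R)-2-[6-(benzyloxy)-5-bromo-2,3-dihydrobenzofuran-2-yl]propan-2-ol
Conditions: NBS (1.05 equiv), MeCN, 0 °C, dark
Reagents that add atoms: N-bromosuccinimide, O=C1CCC(=O)N1Br
Why: Electrophilic aromatic bromination goes to C5, which is para to ring oxygen O1 and ortho to the benzyloxy group, whereas C7 lies crowded between the two oxygens and C4 is meta to both.

Step 7
Reactants: 11 (R)-2-[6-(benzyloxy)-5-bromo-2,3-dihydrobenzofuran-2-yl]propan-2-ol
Product: 13 1-[(R)-6-(benzyloxy)-2-(2-hydroxypropan-2-yl)-2,3-dihydrobenzofuran-5-yl]ethan-1-one, via dilithio species 12 (not isolated)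
Conditions: n-BuLi (2.2 equiv), THF, −78 °C; MeC(O)N(OMe)Me, −78 to 0 °C; NH4Cl aq
Reagents that add atoms: N-methoxy-N-methylacetamide, CC(=O)N(C)OC
Why: Deprotonation of the tertiary alcohol and bromine–lithium exchange give 12, which is acylated in a Weinreb ketone synthesis; the chelated tetrahedral adduct prevents over-addition and the tertiary alcohol needs no protecting group.

Step 8
Reactants: 13 1-[(R)-6-(benzyloxy)-2-(2-hydroxypropan-2-yl)-2,3-dihydrobenzofuran-5-yl]ethan-1-one
Product: 14 1-[(R)-6-hydroxy-2-(2-hydroxypropan-2-yl)-2,3-dihydrobenzofuran-5-yl]ethan-1-one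
Conditions: H2 (1 atm), 10% Pd/C, EtOAc, rt
Reagents that add atoms: none
Why: Catalytic hydrogenolysis of the benzyl ether is carried out before the enone is present; the hydrogen-bonded ortho-hydroxy aryl ketone and the non-benzylic C2–O1 bond should survive mild conditions.

Step 9
Reactants: 15 phenol; 16 isoprene
Product: 18 2,2-dimethylchroman, via 2-prenylphenol 17 (not isolated)
Conditions: Amberlyst 15, heptane–THF, 65 °C; NaOH aq wash
Reagents that add atoms: none
Why: Acid-catalysed Friedel–Crafts prenylation ortho to the hydroxyl gives 17, whose alkene is protonated to the tertiary cation and trapped by the phenol oxygen to close the chroman; para-alkylated by-products remain phenols and are removed by the alkaline wash.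

Step 10
Reactants: 18 2,2-dimethylchroman
Product: 20 2,2-dimethylchroman-6-carbaldehyde, via chloro ether 19 (not isolated)
Conditions: Cl2CHOMe, TiCl4, CH2Cl2, 0 °C; then ice-water
Reagents that add atoms: dichloromethyl methyl ether, COC(Cl)Cl; water, O
Why: Rieche formylation attacks C6, para to the ring oxygen, in preference to the more hindered ortho C8, and α-chloro ether 19 is hydrolysed to the aldehyde on aqueous work-up.

Step 11
Reactants: 14 1-[(R)-6-hydroxy-2-(2-hydroxypropan-2-yl)-2,3-dihydrobenzofuran-5-yl]ethan-1-one; 20 2,2-dimethylchroman-6-carbaldehyde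
Product: 22 (E)-3-(2,2-dimethylchroman-6-yl)-1-[(R)-6-hydroxy-2-(2-hydroxypropan-2-yl)-2,3-dihydrobenzofuran-5-yl]prop-2-en-1-one, via aldol adduct 21 (not isolated)
Conditions: KOH (50% aq), EtOH, rt; then AcOH to pH 5–6, 0 °C
Reagents that add atoms: none
Why: Claisen–Schmidt condensation: the methyl ketone enolate adds to the non-enolisable aldehyde and aldol 21 loses water by E1cB to the thermodynamically preferred (E)-enone; in strong base the ortho-phenoxide resists closure to the flavanone, and the C2 stereocentre, which carries no acidic hydrogen, is untouched.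

**Compound list**

1 | 3-(benzyloxy)phenol | Oc1cccc(OCc2ccccc2)c1 | starting material
2 | 3-methylbut-2-enal | CC(C)=CC=O | starting material
3 | 7-(benzyloxy)-4-(2-methylprop-1-en-1-yl)-2-phenyl-4H-1,3,2-benzodioxaborinine (racemic, formed in the flask) | CC(C)=CC1OB(c2ccccc2)Oc2cc(OCc3ccccc3)ccc12 | intermediate
4 | (6Z)-3-(benzyloxy)-6-(3-methylbut-2-en-1-ylidene)cyclohexa-2,4-dien-1-one (o-quinone methide, formed in the flask) | CC(C)=C/C=C1\C(=O)C=C(OCc2ccccc2)C=C1 | intermediate
5 | 7-(benzyloxy)-2,2-dimethyl-2H-chromene | CC1(C)C=Cc2ccc(OCc3ccccc3)cc2O1 | intermediate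
6 | (3S,4S)-7-(benzyloxy)-3,4-epoxy-2,2-dimethylchroman | CC1(C)Oc2cc(OCc3ccccc3)ccc2[C@@H]3O[C@H]13 | intermediate
7 | (S)-7-(benzyloxy)-2,2-dimethylchroman-3-ol | O[C@H]1Cc2ccc(OCc3ccccc3)cc2OC1(C)C | intermediate
8 | (S)-7-(benzyloxy)-2,2-dimethylchroman-3-yl methanesulfonate | CS(=O)(=O)O[C@H]1Cc2ccc(OCc3ccccc3)cc2OC1(C)C | intermediate
9 | bridged oxiranium ion, O1 bonded to the arene, to C(CH3)2 and to the former C3, which is (R) (formed in the flask) | CC1(C)[C@H]2Cc3ccc(OCc4ccccc4)cc3[O+]12 | intermediate
10 | (R)-2-[6-(benzyloxy)-2,3-dihydrobenzofuran-2-yl]propan-2-ol | CC(C)(O)[C@H]1Cc2ccc(OCc3ccccc3)cc2O1 | intermediate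
11 | (R)-2-[6-(benzyloxy)-5-bromo-2,3-dihydrobenzofuran-2-yl]propan-2-ol | CC(C)(O)[C@H]1Cc2cc(Br)c(OCc3ccccc3)cc2O1 | intermediate
12 | lithium (R)-2-[6-(benzyloxy)-5-lithio-2,3-dihydrobenzofuran-2-yl]propan-2-olate (formed in the flask) | [Li]OC(C)(C)[C@H]1Cc2cc([Li])c(OCc3ccccc3)cc2O1 | intermediate
13 | 1-[(R)-6-(benzyloxy)-2-(2-hydroxypropan-2-yl)-2,3-dihydrobenzofuran-5-yl]ethan-1-one | CC(=O)c1cc2c(cc1OCc1ccccc1)O[C@@H](C(C)(C)O)C2 | intermediate
14 | 1-[(R)-6-hydroxy-2-(2-hydroxypropan-2-yl)-2,3-dihydrobenzofuran-5-yl]ethan-1-one | CC(=O)c1cc2c(cc1O)O[C@@H](C(C)(C)O)C2 | intermediate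
15 | phenol | Oc1ccccc1 | starting material
16 | isoprene (2-methylbuta-1,3-diene) | C=CC(C)=C | starting material
17 | 2-(3-methylbut-2-en-1-yl)phenol (formed in the flask) | CC(C)=CCc1ccccc1O | intermediate
18 | 2,2-dimethylchroman | CC1(C)CCc2ccccc2O1 | intermediate
19 | 6-[chloro(methoxy)methyl]-2,2-dimethylchroman (formed in the flask) | COC(Cl)c1ccc2OC(C)(C)CCc2c1 | intermediate
20 | 2,2-dimethylchroman-6-carbaldehyde | CC1(C)CCc2cc(C=O)ccc2O1 | intermediate
21 | 3-(2,2-dimethylchroman-6-yl)-3-hydroxy-1-[(R)-6-hydroxy-2-(2-hydroxypropan-2-yl)-2,3-dihydrobenzofuran-5-yl]propan-1-one, both carbinol epimers (formed in the flask) | CC1(C)CCc2cc(C(O)CC(=O)c3cc4c(cc3O)O[C@@H](C(C)(C)O)C4)ccc2O1 | intermediate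
22 | (E)-3-(2,2-dimethylchroman-6-yl)-1-[(R)-6-hydroxy-2-(2-hydroxypropan-2-yl)-2,3-dihydrobenzofuran-5-yl]prop-2-en-1-one | CC1(C)CCc2cc(/C=C/C(=O)c3cc4c(cc3O)O[C@@H](C(C)(C)O)C4)ccc2O1 | target

**Step count**

Total steps: 11. Longest linear sequence: 9 (steps 1 to 8, then step 11); the aldehyde branch is steps 9 and 10.

**Steps most likely to fail**

Step 5. The aryloxy oxygen is a weak neighbouring group, so ionisation may be slow or may be diverted into elimination towards C4 or a 1,2-hydride shift from C4 to the oxygen-stabilised benzylic position; the ion may also lose a methyl proton instead of taking up water. The fallback replaces the contraction by the known phenoxide–epoxide 5-exo closure; it sets out from 1 and comes back at 10. Compound 1 is O-alkylated with methyl 2-methylbut-3-en-2-yl carbonate and Pd(PPh3)4 in THF to the tertiary allyl ether 1-(benzyloxy)-3-[(2-methylbut-3-en-2-yl)oxy]benzene F1. Aromatic Claisen rearrangement in N,N-diethylaniline at about 180 °C, mainly to the ortho carbon para to the benzyloxy group, should give 5-(benzyloxy)-2-(3-methylbut-2-en-1-yl)phenol F2. Silylation with TBSCl and imidazole gives [5-(benzyloxy)-2-(3-methylbut-2-en-1-yl)phenoxy](tert-butyl)dimethylsilane F3. Shi epoxidation with the enantiomer of the fructose-derived ketone (the one made from L-sorbose), Oxone (2KHSO5·KHSO4·K2SO4) and K2CO3 in MeCN–dimethoxymethane–water at 0 °C should give, by the spiro transition-state model, {5-(benzyloxy)-2-[((2S)-3,3-dimethyloxiran-2-yl)methyl]phenoxy}(tert-butyl)dimethylsilane F4. Bu4NF in THF then frees the phenoxide, which opens the epoxide 5-exo-tet at the secondary carbon with inversion to give 10.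

Step 2. The epoxide is a very electron-rich benzylic ether and may open or undergo a hydride shift to the chroman-3-one during reaction or handling, which would erode enantiopurity in step 3; facial selectivity may also be insufficient. The fallback sets the stereocentre by ketone reduction instead; it sets out from 5 and comes back at 7. Hydroboration–oxidation of 5 (BH3·THF; then NaOH, H2O2) should place the hydroxyl at C3 and give racemic 7-(benzyloxy)-2,2-dimethylchroman-3-ol F5. Ley–Griffith oxidation (Pr4N[RuO4] cat., N-methylmorpholine N-oxide, CH2Cl2) gives 7-(benzyloxy)-2,2-dimethylchroman-3-one F6. Corey–Bakshi–Shibata reduction with (R)-2-methyl-CBS-oxazaborolidine and BH3·SMe2, which differentiates the quaternary C2 from the C4 methylene, should give (S)-configured 7.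

Step 7. The aryllithium may be quenched by proton transfer from the amide α-hydrogens, returning debrominated material, or the ortho-lithiated benzyl ether may rearrange anionically if the temperature rises. The fallback is a cross-coupling; it sets out from 11 and comes back at 13. Stille coupling of 11 with tributyl(1-ethoxyvinyl)stannane and Pd(PPh3)4 in toluene at 100 °C gives (R)-2-[6-(benzyloxy)-5-(1-ethoxyethenyl)-2,3-dihydrobenzofuran-2-yl]propan-2-ol F7, and brief treatment with 1 M HCl in THF at room temperature hydrolyses the enol ether to 13.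

**Further compounds**

F1 | step 5 | 1-(benzyloxy)-3-[(2-methylbut-3-en-2-yl)oxy]benzene | C=CC(C)(C)Oc1cccc(OCc2ccccc2)c1
F2 | step 5 | 5-(benzyloxy)-2-(3-methylbut-2-en-1-yl)phenol | CC(C)=CCc1ccc(OCc2ccccc2)cc1O
F3 | step 5 | [5-(benzyloxy)-2-(3-methylbut-2-en-1-yl)phenoxy](tert-butyl)dimethylsilane | CC(C)=CCc1ccc(OCc2ccccc2)cc1O[Si](C)(C)C(C)(C)C
F4 | step 5 | {5-(benzyloxy)-2-[((2S)-3,3-dimethyloxiran-2-yl)methyl]phenoxy}(tert-butyl)dimethylsilane | CC1(C)O[C@H]1Cc1ccc(OCc2ccccc2)cc1O[Si](C)(C)C(C)(C)C
F5 | step 2 | racemic 7-(benzyloxy)-2,2-dimethylchroman-3-ol | OC1Cc2ccc(OCc3ccccc3)cc2OC1(C)C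
F6 | step 2 | 7-(benzyloxy)-2,2-dimethylchroman-3-one | O=C1Cc2ccc(OCc3ccccc3)cc2OC1(C)C
F7 | step 7 | (R)-2-[6-(benzyloxy)-5-(1-ethoxyethenyl)-2,3-dihydrobenzofuran-2-yl]propan-2-ol | CCOC(=C)c1cc2c(cc1OCc1ccccc1)O[C@@H](C(C)(C)O)C2
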